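**Retrosynthetic overview**
- Chebulic acid 12 comes from the hexabenzyl lactone 11 by one global hydrogenolysis.
- The lactone ring is the only ring made (the arene is bought as a gallate). It closes when the C3 hydroxyl of 10 attacks the aryl methyl ester; C3 and C4 are set by transfer hydrogenation of keto ester 9 under dynamic kinetic resolution.
- Key C4–C1' disconnection of 9: the lithium enolate 8 of an aryl pyruvate (C4 as nucleophile) is alkylated by (S)-malate triflate 7, in which C1' acts as an α-electrophile (enolonium equivalent). SN2 inversion sets 1'S from the chiral pool.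
- Enolate 8 comes from enol acetate 5, made by Heck coupling of bromogallate 2 with benzyl 2-acetoxyacrylate 4.

Assumption: 1, 3 and 6 are catalogue compounds; C1, O2, C3, C4 follow isochroman-1-one numbering of the target, and C1'/C2' are the succinate carbons. Nothing here has been run; yields and selectivities are expectations.

**Step 1**
Reactants: 1 methyl 3,4,5-tris(benzyloxy)benzoate
Product: 2 methyl 2-bromo-3,4,5-tris(benzyloxy)benzoate
Conditions: NBS (1.05 equiv), MeCN, rt, dark
Reagents that add atoms: N-bromosuccinimide, O=C1CCC(=O)N1Br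
Why: Electrophilic aromatic bromination; the only free ring positions (C2/C6, equivalent) are activated ortho/para by benzyloxy groups, and ionic conditions leave the benzylic CH2 groups alone.

**Step 2**
Reactants: 3 benzyl pyruvate
Product: 4 benzyl 2-acetoxyacrylate
Conditions: Ac2O, pyridine, DMAP (cat.), CH2Cl2, 0 °C → rt
Reagents that add atoms: acetic anhydride, CC(=O)OC(C)=O
Why: O-acetylation of the pyruvate enol (enol ester formation) gives a stable, Heck-competent captodative alkene.

**Step 3**
Reactants: 2 methyl 2-bromo-3,4,5-tris(benzyloxy)benzoate; 4 benzyl 2-acetoxyacrylate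
Product: 5 methyl 2-[(1Z)-2-acetoxy-3-(benzyloxy)-3-oxoprop-1-en-1-yl]-3,4,5-tris(benzyloxy)benzoate
Conditions: Pd2(dba)3 (2.5 mol %), P(t-Bu)3·HBF4 (10 mol %), Cy2NMe (1.5 equiv), dioxane, 90 °C
Reagents that add atoms: none
Why: Mizoroki–Heck reaction; the aryl group adds to the unhindered CH2 terminus and β-hydride elimination can only give the enol acetate, which keeps the pyruvate enol oxygen masked so it cannot close onto the ortho ester.

**Step 4**
Reactants: 5 methyl 2-[(1Z)-2-acetoxy-3-(benzyloxy)-3-oxoprop-1-en-1-yl]-3,4,5-tris(benzyloxy)benzoate; 6 dibenzyl (S)-malate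
Product: 9 tribenzyl (2S)-3-[6-(methoxycarbonyl)-2,3,4-tris(benzyloxy)phenyl]-4-oxobutane-1,2,4-tricarboxylate (both C3 epimers), via malate triflate 7 (not isolated), via lithium enolate 8 (not isolated)
Conditions: 6: Tf2O, 2,6-lutidine, CH2Cl2, −78 °C, cold filtration through silica; 5: BnOLi (from BnOH and n-BuLi, 1.0 equiv), THF, −40 °C; triflate solution added to the enolate (1.2 equiv), −78 → −20 °C
Reagents that add atoms: none
Why: Proposed new method: the chelated lithium Z-enolate of the α-keto ester attacks the α-triflyloxy ester (an enolonium equivalent of succinate) at carbon in an SN2 reaction with clean inversion, turning the S carbinol carbon of L-malate into 1'S and joining two α-carbons into the 1,4-dicarbonyl; the closest known reactions are the inversion-specific displacement of α-triflyloxy esters by malonate anions and the C-alkylation of aryl pyruvate enolates, and the new C4 centre is left as a mixture because step 5 corrects it.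

**Step 5**
Reactants: 9 tribenzyl (2S)-3-[6-(methoxycarbonyl)-2,3,4-tris(benzyloxy)phenyl]-4-oxobutane-1,2,4-tricarboxylate
Product: 11 dibenzyl (2S)-2-[(3S,4S)-3-(benzyloxycarbonyl)-5,6,7-tris(benzyloxy)-1-oxo-3,4-dihydro-1H-isochromen-4-yl]butanedioate, via hydroxy tetraester 10 (not isolated)
Conditions: RuCl(TsDPEN)(p-cymene) (2 mol %, the enantiomer that gives the 3S lactone), HCO2H/Et3N 5:2, DMF, 40 °C; then TsOH·H2O (10 mol %), 5 Å sieves, toluene, 70 °C
Reagents that add atoms: none
Why: Noyori–Ikariya asymmetric transfer hydrogenation with dynamic kinetic resolution of a β-aryl α-keto ester; the handedness of the catalyst is expected to set 3S (ester in the aryl-type position of the Noyori model), the acidic benzylic C4–H epimerises through the enol so only the Felkin-matched 4S epimer is reduced while C1' (α to an ester only) is untouched, and acid then closes the conjugated trans lactone onto the methyl benzoate, driven by trapping of methanol.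

**Step 6**
Reactants: 11 dibenzyl (2S)-2-[(3S,4S)-3-(benzyloxycarbonyl)-5,6,7-tris(benzyloxy)-1-oxo-3,4-dihydro-1H-isochromen-4-yl]butanedioate
Product: 12 chebulic acid
Conditions: H2 (1 atm), 10% Pd/C, THF/H2O 9:1, rt
Reagents that add atoms: none
Why: Catalytic hydrogenolysis removes the three aryl benzyl ethers and three benzyl esters under neutral conditions that leave the lactone, the benzylic C4–C bonds and all three stereocentres untouched.

**Compound list**
1 | methyl 3,4,5-tris(benzyloxy)benzoate | COC(=O)c1cc(OCc2ccccc2)c(OCc2ccccc2)c(OCc2ccccc2)c1 | starting material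
2 | methyl 2-bromo-3,4,5-tris(benzyloxy)benzoate | COC(=O)c1cc(OCc2ccccc2)c(OCc2ccccc2)c(OCc2ccccc2)c1Br | intermediate
3 | benzyl pyruvate | CC(=O)C(=O)OCc1ccccc1 | starting material
4 | benzyl 2-acetoxyacrylate | C=C(OC(C)=O)C(=O)OCc1ccccc1 | intermediate
5 | methyl 2-[(1Z)-2-acetoxy-3-(benzyloxy)-3-oxoprop-1-en-1-yl]-3,4,5-tris(benzyloxy)benzoate | COC(=O)c1cc(OCc2ccccc2)c(OCc2ccccc2)c(OCc2ccccc2)c1/C=C(\OC(C)=O)C(=O)OCc1ccccc1 | intermediate
6 | dibenzyl (S)-malate | O=C(OCc1ccccc1)C[C@H](O)C(=O)OCc1ccccc1 | starting material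
7 | dibenzyl (2S)-2-{[(trifluoromethyl)sulfonyl]oxy}butanedioate (malate triflate) | O=C(OCc1ccccc1)C[C@H](OS(=O)(=O)C(F)(F)F)C(=O)OCc1ccccc1 | intermediate
8 | lithium (1Z)-3-(benzyloxy)-1-[6-(methoxycarbonyl)-2,3,4-tris(benzyloxy)phenyl]-3-oxoprop-1-en-2-olate (lithium enolate) | [Li+].COC(=O)c1cc(OCc2ccccc2)c(OCc2ccccc2)c(OCc2ccccc2)c1/C=C(\[O-])C(=O)OCc1ccccc1 | intermediate
9 | tribenzyl (2S)-3-[6-(methoxycarbonyl)-2,3,4-tris(benzyloxy)phenyl]-4-oxobutane-1,2,4-tricarboxylate (both C3 epimers) | COC(=O)c1cc(OCc2ccccc2)c(OCc2ccccc2)c(OCc2ccccc2)c1C([C@H](CC(=O)OCc1ccccc1)C(=O)OCc1ccccc1)C(=O)C(=O)OCc1ccccc1 | intermediate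
10 | tribenzyl (2S,3S,4S)-4-hydroxy-3-[6-(methoxycarbonyl)-2,3,4-tris(benzyloxy)phenyl]butane-1,2,4-tricarboxylate (hydroxy tetraester) | COC(=O)c1cc(OCc2ccccc2)c(OCc2ccccc2)c(OCc2ccccc2)c1[C@H]([C@H](CC(=O)OCc1ccccc1)C(=O)OCc1ccccc1)[C@H](O)C(=O)OCc1ccccc1 | intermediate
11 | dibenzyl (2S)-2-[(3S,4S)-3-(benzyloxycarbonyl)-5,6,7-tris(benzyloxy)-1-oxo-3,4-dihydro-1H-isochromen-4-yl]butanedioate | O=C(OCc1ccccc1)C[C@H](C(=O)OCc1ccccc1)[C@H]1c2c(cc(OCc3ccccc3)c(OCc3ccccc3)c2OCc2ccccc2)C(=O)O[C@@H]1C(=O)OCc1ccccc1 | intermediate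
12 | chebulic acid, (2S)-2-[(3S,4S)-3-carboxy-5,6,7-trihydroxy-1-oxo-3,4-dihydro-1H-isochromen-4-yl]butanedioic acid | O=C(O)C[C@H](C(=O)O)[C@H]1c2c(cc(O)c(O)c2O)C(=O)O[C@@H]1C(=O)O | target

**Totals**
Total step count: 6. Longest linear sequence: 5 steps (1 → 2 → 5 → 9 → 11 → 12).

**Steps most likely to fail**

Step 4 is the weakest. The enolate carbon carries a di-ortho-substituted aryl group and must attack a secondary triflate. O-alkylation of the enolate may compete. Elimination of the triflate to dibenzyl fumarate followed by Michael addition would give the same constitution but racemic C1', so the configuration at C1' of 9 must be checked. The fallback changes the order of bond formation and sets out from 4 (with 6 converted to triflate 7 as before). BnOLi cleaves 4 to the lithium enolate of benzyl pyruvate F1, whose unhindered CH2 terminus is alkylated by 7 to tribenzyl (2R)-4-oxobutane-1,2,4-tricarboxylate F2. F2 has the same spatial arrangement at the malate-derived carbon; only the descriptor letter changes because the aryl group is absent. The aryl group is then attached by Pd-catalysed β-arylation of the keto ester enolate of F2 with bromide 2 (Pd2(dba)3, P(t-Bu)3·HBF4, K3PO4, toluene, 100 °C), which comes back to the route at 9.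

Step 5 is next. The dynamic resolution needs C4 to epimerise faster than the ketone is reduced, and the crowded keto ester may instead close to an enol lactone or reduce without stereoconvergence. The fallback sets out from 9 and gives up the dynamic resolution. TsOH in hot toluene closes 9, with loss of methanol, to the enol lactone benzyl 5,6,7-tris(benzyloxy)-4-[(2S)-1,4-bis(benzyloxy)-1,4-dioxobutan-2-yl]-1-oxo-1H-isochromene-3-carboxylate F3. The tetrasubstituted C3=C4 bond is hydrogenated with [Ir(cod)(PCy3)(py)]PF6 and H2 in CH2Cl2, which leaves benzyl groups intact, to the cis lactone dibenzyl (2S)-2-[(3R,4S)-3-(benzyloxycarbonyl)-5,6,7-tris(benzyloxy)-1-oxo-3,4-dihydro-1H-isochromen-4-yl]butanedioate F4, separated from its 4R partner by chromatography. DBU in toluene then epimerises the acidic C3 to the trans lactone, coming back at 11.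

Step 3 is third. The aryl bromide is flanked by an ester and a benzyloxy group, so oxidative addition and insertion may be slow and the acrylate may polymerise.

**Further compounds**
F1 | step 4 | lithium 3-(benzyloxy)-3-oxoprop-1-en-2-olate (lithium enolate of benzyl pyruvate) | [Li+].C=C([O-])C(=O)OCc1ccccc1
F2 | step 4 | tribenzyl (2R)-4-oxobutane-1,2,4-tricarboxylate | O=C(OCc1ccccc1)C[C@H](C(=O)OCc1ccccc1)CC(=O)C(=O)OCc1ccccc1
F3 | step 5 | benzyl 5,6,7-tris(benzyloxy)-4-[(2S)-1,4-bis(benzyloxy)-1,4-dioxobutan-2-yl]-1-oxo-1H-isochromene-3-carboxylate | O=C(OCc1ccccc1)C[C@H](C(=O)OCc1ccccc1)C1=C(C(=O)OCc2ccccc2)OC(=O)c2cc(OCc3ccccc3)c(OCc3ccccc3)c(OCc3ccccc3)c21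
F4 | step 5 | dibenzyl (2S)-2-[(3R,4S)-3-(benzyloxycarbonyl)-5,6,7-tris(benzyloxy)-1-oxo-3,4-dihydro-1H-isochromen-4-yl]butanedioate | O=C(OCc1ccccc1)C[C@H](C(=O)OCc1ccccc1)[C@H]1c2c(cc(OCc3ccccc3)c(OCc3ccccc3)c2OCc2ccccc2)C(=O)O[C@H]1C(=O)OCc1ccccc1
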